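The teal flask, with twice the reagent of the grey flask, reads higher in target: 43.5% against 19.4%, each a mean of readings over its plateau.

all flasks: starting material 0.13 M

|  | reagent | remark | time |
|---|---|---|---|
| grey | 2 equiv | the very flask that is asked about, followed so far |  |
| teal | 4 equiv | run made earlier |  |
| flask | 2.00 equiv |  | 8.0 min |

grey run (percent of the starting material charged)

| time / min | target / % |
|---|---|
| 1.00 | 20.5 |
| 2.50 | 19.6 |
| 3.00 | 21.5 |
| 5.00 | 18.9 |
| 6.00 | 17.6 |
| 8.00 | 18.5 |

teal run (percent of the starting material charged)

| time / s | target / % |
|---|---|
| 10.0 | 37.8 |
| 15.0 | 44.5 |
| 25.0 | 42.0 |
| 40.0 | 43.4 |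
| 60.0 | 42.9 |
| 80.0 | 43.9 |
| 90.0 | 44.5 |

(standard deviation of a reading: 1 percentage point)

- larch: change nothing and wait 15 min more
- maple: at 8.0 min add reagent, 100% of the amount charged, then wait 15 min
- birch: at 8.0 min add starting material, 50.0% of the amount charged, then wait 15 min

- target, in percent of the starting material first charged, at 8.0 min
- what to do for the largest gain in target; "none" if nothing gains more than 2 percentage points (larch / maple / birch / none)
- target present, in percent of the starting material first charged, after larch
- target present, in percent of the starting material first charged, after maple

- additions bring no volume worth counting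
- the analysis behind the earlier runs scatters by 1 percentage point, standard deviation
- a reading or a percentage of target counts all its forms, free or not

We take the plateau as a balance. Suppose starting material quickly takes up one reagent to give a first form, and that form reversibly takes a second reagent to give target. Everything not target then sits in the first form, and the free reagent follows by subtraction:

grey: 2.30 M⁻¹

teal: 2.31 M⁻¹

This balance ratio, target divided by the first form and by the free reagent, agrees between the runs.

So, for the grey flask, we read target as a balance, not as a product piling up. But its readings sink, from 20.5% up to 3.00 min to 18.3% from 5.00 min on. With the ratio frozen, that means material is leaving the balance. We expect about 18.3% now. Don't wait. Add reagent: 100% more makes the recipe teal's, and 43.5% is what that gives if nothing has left.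

The forecast says 18.8% now, maple as the choice, 17.5% after larch and 41% after maple. On waiting it says: “This may be noise or slow target loss, so waiting gives no gain and perhaps a loss.”

The flask gives 17.3%, 11.8% after larch and 25.9% after maple, and that last value is lower than the forecast's 41%.

    starting material + reagent ⇌ intermediate C (K = 130 M⁻¹, k = 0.769 M⁻¹ s⁻¹)
    starting material → intermediate A (k = 0.0247 s⁻¹)
    reagent + intermediate C ⇌ target (K = 2.60 M⁻¹, k = 0.441 M⁻¹ s⁻¹)
    intermediate A ⇌ intermediate B (K = 11.0, k = 0.0128 s⁻¹)
    starting material + target ⇌ idle adduct, settled at all times (K = 1.60 M⁻¹)

In the grey flask at 8.00 min, reagent and intermediate C relax with target with a half-life of 2.62 s by this step alone, both ways together, shorter than the 8.0 min of the run, while intermediate C is made at 0.183 of the rate at which it is used up, each step taken net. The balance ratio, set on the 40.9% intermediate C and the 62.2% of the reagent's charge standing then, gives 15.2% target against 17.3%. In the neighbour flask at 0.22 M, its 43.7% intermediate C and 52.0% of the reagent's charge give 23.0%, and that flask holds 26.1%.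

(The runs stem from a simulated flask for an exercise; noise was put on by code.)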